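**Plan**

- Retrosynthesis: the five MOM ethers come off first. Next the C5–CH2 bond of the ring A side chain is cut (Heck arylation of an aryl vinyl carbinol, which gives the saturated ketone directly). Then C2–C3 and O1–C2 are cut together. Last are the C–C bond beside the sulfone in the α-tosyl ketone and the S–CH2 bond of the sulfonium salt.
- Enabling feature: C2 carries only H and the 4-hydroxyphenyl ring and lies between O1 and C3, so it can be the carbon of a benzylic sulfonium ylide. O1, C7a, C3a and C3 with its 2,4-dihydroxybenzoyl group are the four atoms of an ortho-quinone methide of ring A.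
- Forward order: ring A sulfone plus aldehyde gives α-tosyl ketone 10; thiolane plus benzyl bromide gives salt 17; the dihydrofuran, the only ring made, closes in the [4+1] step; the C5 chain is then attached and the phenols are freed.
- Stereochemistry: C2 comes from the C2-symmetric (2S,5S)-2,5-dimethylthiolane (made from (2R,5R)-hexane-2,5-diol) through facial control of the ylide and one inversion. C3 settles trans by equilibration α to the ketone.

Key step: step 13

Assumption: the sense of induction follows the usual model for 2,5-dimethylthiolanium benzylides (aryl group turned away from the ring, electrophile anti to the methyl group cis to the ylide carbon, one inversion at the ylide carbon on closure). On that model the (2S,5S)-sulfide gives 2S; the enantiomeric diol would be taken if the opposite sense were found.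

**Step 1**
Reactants: 1 2-hydroxy-5-iodobenzaldehyde
Product: 2 2-(hydroxymethyl)-4-iodophenol
Conditions: NaBH4, MeOH, 0 °C
Reagents that add atoms: none
Why: Borohydride reduction of the aryl aldehyde is chemoselective and leaves the aryl iodide and the phenol untouched.

**Step 2**
Reactants: 2 2-(hydroxymethyl)-4-iodophenol
Product: 3 4-iodo-2-[(4-methylbenzenesulfonyl)methyl]phenol
Conditions: 4-MeC6H4SO2Na, HCO2H/H2O, 50 °C
Reagents that add atoms: sodium 4-methylbenzenesulfinate, [Na+].[O-]S(=O)c1ccc(C)cc1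
Why: Under acid the ortho-hydroxybenzyl alcohol ionises and is captured at sulfur by the sulfinate, the standard S-alkylation route to 2-(sulfonylmethyl)phenols.

**Step 3**
Reactants: 3 4-iodo-2-[(4-methylbenzenesulfonyl)methyl]phenol
Product: 4 {4-iodo-2-[(4-methylbenzenesulfonyl)methyl]phenoxy}tri(propan-2-yl)silane
Conditions: TIPSCl, imidazole, DMF, rt
Reagents that add atoms: chlorotri(propan-2-yl)silane, CC(C)[Si](Cl)(C(C)C)C(C)C
Why: Imidazole-mediated silyl ether formation masks the phenol so that base cannot expel sulfinate in step 5, and the bulky silyl group resists migration to carbon or to an alkoxide.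

**Step 4**
Reactants: 5 2,4-dihydroxybenzaldehyde
Product: 6 2,4-bis(methoxymethoxy)benzaldehyde
Conditions: MOMCl, i-Pr2NEt, CH2Cl2, 0 °C to reflux
Reagents that add atoms: chloromethyl methyl ether, COCCl
Why: Williamson-type alkylation of both phenols; warming with excess reagent also alkylates the hydrogen-bonded 2-hydroxyl.

**Step 5**
Reactants: 4 {4-iodo-2-[(4-methylbenzenesulfonyl)methyl]phenoxy}tri(propan-2-yl)silane; 6 2,4-bis(methoxymethoxy)benzaldehyde
Product: 8 1-[2,4-bis(methoxymethoxy)phenyl]-2-{5-iodo-2-[tri(propan-2-yl)silyloxy]phenyl}-2-(4-methylbenzenesulfonyl)ethan-1-ol (racemic, both diastereomers), via α-lithio sulfone 7 (not isolated)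
Conditions: LiN(SiMe3)2, THF, −78 °C; then 6; AcOH quench at −78 °C
Reagents that add atoms: none
Why: The amide base deprotonates the benzylic sulfone without touching the aryl iodide and the sulfonyl carbanion adds to the aldehyde (first stage of a Julia-type coupling); both new stereocentres are erased in steps 6 and 13.

**Step 6**
Reactants: 8 the β-hydroxy sulfone from step 5
Product: 9 1-[2,4-bis(methoxymethoxy)phenyl]-2-{5-iodo-2-[tri(propan-2-yl)silyloxy]phenyl}-2-(4-methylbenzenesulfonyl)ethan-1-one (racemic)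
Conditions: Dess–Martin periodinane, CH2Cl2, rt
Reagents that add atoms: none
Why: Dess–Martin oxidation turns the secondary alcohol into the ketone under near-neutral conditions that MOM and silyl ethers tolerate.

**Step 7**
Reactants: 9 the silyl-protected α-tosyl ketone
Product: 10 1-[2,4-bis(methoxymethoxy)phenyl]-2-(2-hydroxy-5-iodophenyl)-2-(4-methylbenzenesulfonyl)ethan-1-one (racemic)
Conditions: Bu4NF, AcOH (1:1), THF, 0 °C
Reagents that add atoms: none
Why: Buffered fluoride desilylation frees the phenol, and acetic acid protonates the phenoxide at once so that sulfinate is not expelled prematurely.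

**Step 8**
Reactants: 11 (2R,5R)-hexane-2,5-diol
Product: 12 (2R,5R)-hexane-2,5-diyl dimethanesulfonate
Conditions: MsCl, Et3N, CH2Cl2, 0 °C
Reagents that add atoms: methanesulfonyl chloride, CS(Cl)(=O)=O
Why: Mesylation activates both secondary alcohols with retention at carbon.

**Step 9**
Reactants: 12 (2R,5R)-hexane-2,5-diyl dimethanesulfonate
Product: 13 (2S,5S)-2,5-dimethylthiolane
Conditions: Na2S, DMSO, rt
Reagents that add atoms: sodium sulfide, [Na+].[Na+].[S-2]
Why: Double SN2 displacement by sulfide closes the thiolane with inversion at both carbons, converting the (2R,5R)-dimesylate into the C2-symmetric (2S,5S)-sulfide.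

**Step 10**
Reactants: 14 4-(hydroxymethyl)phenol
Product: 15 [4-(methoxymethoxy)phenyl]methanol
Conditions: NaH (1.0 equiv), THF/DMF, 0 °C; MOMCl (1.0 equiv)
Reagents that add atoms: chloromethyl methyl ether, COCCl
Why: One equivalent of NaH forms only the phenoxide, far more acidic than the benzylic alcohol, and this is alkylated selectively (Williamson ether synthesis).

**Step 11**
Reactants: 15 [4-(methoxymethoxy)phenyl]methanol
Product: 16 1-(bromomethyl)-4-(methoxymethoxy)benzene
Conditions: CBr4, PPh3, CH2Cl2, 0 °C; used at once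
Reagents that add atoms: tetrabromomethane, BrC(Br)(Br)Br
Why: Appel bromination converts the benzylic alcohol into the bromide under neutral conditions that spare the MOM ether.

**Step 12**
Reactants: 16 1-(bromomethyl)-4-(methoxymethoxy)benzene; 13 (2S,5S)-2,5-dimethylthiolane
Product: 17 (2S,5S)-1-{[4-(methoxymethoxy)phenyl]methyl}-2,5-dimethylthiolan-1-ium tetrafluoroborate
Conditions: NaBF4, acetone, rt, dark
Reagents that add atoms: sodium tetrafluoroborate, [Na+].F[B-](F)(F)F
Why: S-Alkylation of the sulfide by the reactive benzylic bromide, with exchange to a non-nucleophilic counter-ion so that the salt does not revert; the C2-symmetric sulfide can give only one sulfonium salt.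

**Step 13**
Reactants: 10 1-[2,4-bis(methoxymethoxy)phenyl]-2-(2-hydroxy-5-iodophenyl)-2-(4-methylbenzenesulfonyl)ethan-1-one; 17 (2S,5S)-1-{[4-(methoxymethoxy)phenyl]methyl}-2,5-dimethylthiolan-1-ium tetrafluoroborate
Product: 21 [2,4-bis(methoxymethoxy)phenyl]{(2S,3S)-5-iodo-2-[4-(methoxymethoxy)phenyl]-2,3-dihydro-1-benzofuran-3-yl}methanone, via sulfonium ylide 18 (not isolated), via acyl ortho-quinone methide 19 (not isolated), via betaine 20 (not isolated)
Conditions: 17 (1.5 equiv), Cs2CO3 (3 equiv), CH2Cl2/t-BuOH 5:1, 0 °C to rt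
Reagents that add atoms: none
Why: Proposed new method: Cs2CO3 converts 10 into its phenoxide, which expels sulfinate to give the acyl ortho-quinone methide 19, and deprotonates 17 to the benzylide 18; the ylide carbon adds to the doubly activated methide carbon (C2–C3), ring A rearomatises to betaine 20, and the phenoxide displaces the sulfide at C2 by 5-exo-tet substitution with inversion (O1–C2), closing the dihydrofuran and releasing sulfide 13. The closest known reaction type is the carbonate-mediated [4+1] annulation of 2-(1-tosylalkyl)phenols with sulfonium ylides to trans-2,3-dihydrobenzofurans, combined with benzylide transfer from C2-symmetric thiolanium salts to aldehydes; an aroyl group on the methide carbon together with a benzylide partner is untested. C2 is controlled by the thiolane: the methyl group cis to the ylide carbon screens one ylide face, rearomatisation makes C–C bond formation irreversible, and the single SN2 inversion then gives 2S on the stated model. C3 is set thermodynamically, because C3–H is α to the ketone and equilibrates under carbonate to the trans (2S,3S) isomer. The step needs sulfinate loss from the phenoxide tautomer to outrun benzyl transfer from 17 to the more stable enolate of 10, which the protic co-solvent (raising the phenoxide share) and the high electrophilicity of 19 are meant to secure, and it needs ring closure to beat E1cB loss of sulfide from 20, which the para-alkoxybenzylic sulfonium carbon and the five-membered transition state favour. Once closed, the product should resist base-induced ring opening because the C2–O1 bond lies in the nodal plane of the C3 enolate.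

**Step 14**
Reactants: 6 2,4-bis(methoxymethoxy)benzaldehyde
Product: 22 1-[2,4-bis(methoxymethoxy)phenyl]prop-2-en-1-ol (racemic)
Conditions: CH2=CHMgBr, THF, 0 °C; NH4Cl quench
Reagents that add atoms: vinylmagnesium bromide, C=C[Mg]Br
Why: Grignard 1,2-addition to the aryl aldehyde; the carbinol centre is racemic and is lost in step 15.

**Step 15**
Reactants: 21 the iodo dihydrobenzofuran ketone from step 13; 22 1-[2,4-bis(methoxymethoxy)phenyl]prop-2-en-1-ol
Product: 24 3-{(2S,3S)-3-[2,4-bis(methoxymethoxy)benzoyl]-2-[4-(methoxymethoxy)phenyl]-2,3-dihydro-1-benzofuran-5-yl}-1-[2,4-bis(methoxymethoxy)phenyl]propan-1-one, via enol 23 (not isolated)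
Conditions: Pd(OAc)2 (5 mol %), Bu4NCl, NaHCO3, DMF, 45 °C
Reagents that add atoms: none
Why: Mizoroki–Heck arylation of the allylic alcohol under ligand-free phase-transfer conditions puts the aryl group on the terminal carbon, and β-hydride elimination towards the carbinol gives the enol and hence the saturated ketone directly; the bicarbonate base leaves C2 and C3 untouched.

**Step 16**
Reactants: 24 the penta-MOM diketone from step 15
Product: 25 3-[(2S,3S)-3-(2,4-dihydroxybenzoyl)-2-(4-hydroxyphenyl)-2,3-dihydro-1-benzofuran-5-yl]-1-(2,4-dihydroxyphenyl)propan-1-one (CNP0136359.1)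
Conditions: HCl (3 M aq.), MeOH, 40 °C
Reagents that add atoms: none
Why: Acid-catalysed acetal methanolysis removes all five MOM groups; C3 already sits in its thermodynamic trans arrangement and no bond to C2 is broken.

**Compound list**

1 | 2-hydroxy-5-iodobenzaldehyde | O=Cc1cc(I)ccc1O | starting material
2 | 2-(hydroxymethyl)-4-iodophenol | OCc1cc(I)ccc1O | intermediate
3 | 4-iodo-2-[(4-methylbenzenesulfonyl)methyl]phenol | Cc1ccc(cc1)S(=O)(=O)Cc1cc(I)ccc1O | intermediate
4 | {4-iodo-2-[(4-methylbenzenesulfonyl)methyl]phenoxy}tri(propan-2-yl)silane | Cc1ccc(cc1)S(=O)(=O)Cc1cc(I)ccc1O[Si](C(C)C)(C(C)C)C(C)C | intermediate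
5 | 2,4-dihydroxybenzaldehyde | O=Cc1ccc(O)cc1O | starting material
6 | 2,4-bis(methoxymethoxy)benzaldehyde | O=Cc1ccc(OCOC)cc1OCOC | intermediate
7 | α-lithio derivative of sulfone 4 (formed in the flask) | Cc1ccc(cc1)S(=O)(=O)C([Li])c1cc(I)ccc1O[Si](C(C)C)(C(C)C)C(C)C | intermediate
8 | 1-[2,4-bis(methoxymethoxy)phenyl]-2-{5-iodo-2-[tri(propan-2-yl)silyloxy]phenyl}-2-(4-methylbenzenesulfonyl)ethan-1-ol (racemic, diastereomer mixture) | OC(c1ccc(OCOC)cc1OCOC)C(c1cc(I)ccc1O[Si](C(C)C)(C(C)C)C(C)C)S(=O)(=O)c1ccc(C)cc1 | intermediate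
9 | 1-[2,4-bis(methoxymethoxy)phenyl]-2-{5-iodo-2-[tri(propan-2-yl)silyloxy]phenyl}-2-(4-methylbenzenesulfonyl)ethan-1-one (racemic) | O=C(c1ccc(OCOC)cc1OCOC)C(c1cc(I)ccc1O[Si](C(C)C)(C(C)C)C(C)C)S(=O)(=O)c1ccc(C)cc1 | intermediate
10 | 1-[2,4-bis(methoxymethoxy)phenyl]-2-(2-hydroxy-5-iodophenyl)-2-(4-methylbenzenesulfonyl)ethan-1-one (racemic) | O=C(c1ccc(OCOC)cc1OCOC)C(c1cc(I)ccc1O)S(=O)(=O)c1ccc(C)cc1 | intermediate
11 | (2R,5R)-hexane-2,5-diol | C[C@@H](O)CC[C@@H](C)O | starting material
12 | (2R,5R)-hexane-2,5-diyl dimethanesulfonate | C[C@@H](OS(C)(=O)=O)CC[C@@H](C)OS(C)(=O)=O | intermediate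
13 | (2S,5S)-2,5-dimethylthiolane | C[C@H]1CC[C@H](C)S1 | intermediate
14 | 4-(hydroxymethyl)phenol | OCc1ccc(O)cc1 | starting material
15 | [4-(methoxymethoxy)phenyl]methanol | OCc1ccc(OCOC)cc1 | intermediate
16 | 1-(bromomethyl)-4-(methoxymethoxy)benzene | BrCc1ccc(OCOC)cc1 | intermediate
17 | (2S,5S)-1-{[4-(methoxymethoxy)phenyl]methyl}-2,5-dimethylthiolan-1-ium tetrafluoroborate | C[C@H]1CC[C@H](C)[S+]1Cc1ccc(OCOC)cc1.F[B-](F)(F)F | intermediate
18 | (2S,5S)-2,5-dimethylthiolan-1-ium-1-yl [4-(methoxymethoxy)phenyl]methanide, the benzylide (formed in the flask) | C[C@H]1CC[C@H](C)[S+]1[CH-]c1ccc(OCOC)cc1 | intermediate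
19 | 6-{2-[2,4-bis(methoxymethoxy)phenyl]-2-oxoethylidene}-4-iodocyclohexa-2,4-dien-1-one, the acyl ortho-quinone methide (formed in the flask) | O=C1C=CC(I)=CC1=CC(=O)c1ccc(OCOC)cc1OCOC | intermediate
20 | 2-{3-[2,4-bis(methoxymethoxy)phenyl]-1-[(2S,5S)-2,5-dimethylthiolan-1-ium-1-yl]-1-[4-(methoxymethoxy)phenyl]-3-oxopropan-2-yl}-4-iodophenolate, the betaine, (1R) at the sulfonium-bearing carbon, C-2 of the chain unassigned (formed in the flask) | [O-]c1ccc(I)cc1C(C(=O)c1ccc(OCOC)cc1OCOC)[C@H](c1ccc(OCOC)cc1)[S+]1[C@@H](C)CC[C@@H]1C | intermediate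
21 | [2,4-bis(methoxymethoxy)phenyl]{(2S,3S)-5-iodo-2-[4-(methoxymethoxy)phenyl]-2,3-dihydro-1-benzofuran-3-yl}methanone | Ic1ccc2c(c1)[C@H](C(=O)c1ccc(OCOC)cc1OCOC)[C@@H](c1ccc(OCOC)cc1)O2 | intermediate
22 | 1-[2,4-bis(methoxymethoxy)phenyl]prop-2-en-1-ol (racemic) | C=CC(O)c1ccc(OCOC)cc1OCOC | intermediate
23 | enol form of ketone 24 (formed in the flask) | OC(=CCc1ccc2c(c1)[C@H](C(=O)c1ccc(OCOC)cc1OCOC)[C@@H](c1ccc(OCOC)cc1)O2)c1ccc(OCOC)cc1OCOC | intermediate
24 | 3-{(2S,3S)-3-[2,4-bis(methoxymethoxy)benzoyl]-2-[4-(methoxymethoxy)phenyl]-2,3-dihydro-1-benzofuran-5-yl}-1-[2,4-bis(methoxymethoxy)phenyl]propan-1-one | O=C(CCc1ccc2c(c1)[C@H](C(=O)c1ccc(OCOC)cc1OCOC)[C@@H](c1ccc(OCOC)cc1)O2)c1ccc(OCOC)cc1OCOC | intermediate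
25 | 3-[(2S,3S)-3-(2,4-dihydroxybenzoyl)-2-(4-hydroxyphenyl)-2,3-dihydro-1-benzofuran-5-yl]-1-(2,4-dihydroxyphenyl)propan-1-one | O=C(CCc1ccc2c(c1)[C@H](C(=O)c1ccc(O)cc1O)[C@@H](c1ccc(O)cc1)O2)c1ccc(O)cc1O | target

**Count**

Total steps: 16. Longest linear sequence: 9 steps (1, 2, 3, 5, 6, 7, 13, 15, 16).

**Steps most likely to fail**

1. Step 13 (proposed new method). The monoanion of 10 may rest as the enolate, so that sulfinate loss is slow and benzyl transfer from 17 to the enolate, phenoxide or sulfinate takes over. The betaine may also lose the sulfide by elimination, with non-selective reclosure, and facial selectivity of the ylide may be weak. The fallback uses known chemistry, sets out from 16 and rejoins at 24. 2-(5-Bromo-2-hydroxyphenyl)acetic acid is esterified (MeOH, H2SO4) to methyl 2-(5-bromo-2-hydroxyphenyl)acetate F1. Alkylation of F1 with 16 (K2CO3, DMF) gives methyl 2-(5-bromo-2-{[4-(methoxymethoxy)phenyl]methoxy}phenyl)acetate F2. Diazo transfer (4-acetamidobenzenesulfonyl azide, DBU, MeCN) gives methyl 2-(5-bromo-2-{[4-(methoxymethoxy)phenyl]methoxy}phenyl)-2-diazoacetate F3. Enantioselective intramolecular insertion of the rhodium carbenoid into the benzylic ether C–H bond, with dirhodium tetrakis[N-phthaloyl-(R)-tert-leucinate], Rh2(R-PTTL)4, or its enantiomer as needed for 2S (toluene, −60 °C), should give the cis ester methyl (2S,3R)-5-bromo-2-[4-(methoxymethoxy)phenyl]-2,3-dihydro-1-benzofuran-3-carboxylate F4. NaOMe in MeOH epimerises C3 to the trans ester methyl (2S,3S)-5-bromo-2-[4-(methoxymethoxy)phenyl]-2,3-dihydro-1-benzofuran-3-carboxylate F5. MeNH(OMe)·HCl with i-PrMgCl gives (2S,3S)-5-bromo-N-methoxy-2-[4-(methoxymethoxy)phenyl]-N-methyl-2,3-dihydro-1-benzofuran-3-carboxamide F6. 4-Bromoresorcinol with MOMCl and i-Pr2NEt gives 1-bromo-2,4-bis(methoxymethoxy)benzene F7; its lithium reagent (n-BuLi, THF, −78 °C) adds to F6 to give [2,4-bis(methoxymethoxy)phenyl]{(2S,3S)-5-bromo-2-[4-(methoxymethoxy)phenyl]-2,3-dihydro-1-benzofuran-3-yl}methanone F8. F8 takes the place of 21 in step 15, run at about 90 °C, and gives 24.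

2. Step 15. β-Hydride elimination may run towards the benzylic side and give the arylated allylic alcohol instead of the ketone, or palladium hydride may isomerise 22 before coupling. The fallback sets out from 21 and 22 and rejoins at 24. MnO2 in CH2Cl2 oxidises 22 to 1-[2,4-bis(methoxymethoxy)phenyl]prop-2-en-1-one F9. Heck coupling of 21 with F9 (Pd(OAc)2, Bu4NCl, NaHCO3, DMF, 40 °C) gives (E)-3-{(2S,3S)-3-[2,4-bis(methoxymethoxy)benzoyl]-2-[4-(methoxymethoxy)phenyl]-2,3-dihydro-1-benzofuran-5-yl}-1-[2,4-bis(methoxymethoxy)phenyl]prop-2-en-1-one F10. Conjugate reduction of F10 with [(Ph3P)CuH]6 in wet benzene at rt gives 24; here the alkene position no longer depends on the direction of β-hydride elimination.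

3. Step 5. The addition of the hindered, stabilised carbanion may revert on warming, or the silyl group may move from the phenolic oxygen to the new alkoxide and trigger sulfinate loss. The fallback sets out from 4 and rejoins at 9, skipping 8 and step 6. Methyl 2,4-dihydroxybenzoate with MOMCl and i-Pr2NEt gives methyl 2,4-bis(methoxymethoxy)benzoate F11. Sulfone 4 is deprotonated with LiN(SiMe3)2 (2.2 equiv, THF, −78 to 0 °C) and acylated with F11. This should give 9 directly, since deprotonation of the β-keto sulfone product makes the acylation irreversible.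

**Further compounds**

F1 | step 13 | methyl 2-(5-bromo-2-hydroxyphenyl)acetate | COC(=O)Cc1cc(Br)ccc1O
F2 | step 13 | methyl 2-(5-bromo-2-{[4-(methoxymethoxy)phenyl]methoxy}phenyl)acetate | COC(=O)Cc1cc(Br)ccc1OCc1ccc(OCOC)cc1
F3 | step 13 | methyl 2-(5-bromo-2-{[4-(methoxymethoxy)phenyl]methoxy}phenyl)-2-diazoacetate | COC(=O)C(=[N+]=[N-])c1cc(Br)ccc1OCc1ccc(OCOC)cc1
F4 | step 13 | methyl (2S,3R)-5-bromo-2-[4-(methoxymethoxy)phenyl]-2,3-dihydro-1-benzofuran-3-carboxylate | Brc1ccc2c(c1)[C@@H](C(=O)OC)[C@@H](c1ccc(OCOC)cc1)O2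
F5 | step 13 | methyl (2S,3S)-5-bromo-2-[4-(methoxymethoxy)phenyl]-2,3-dihydro-1-benzofuran-3-carboxylate | Brc1ccc2c(c1)[C@H](C(=O)OC)[C@@H](c1ccc(OCOC)cc1)O2
F6 | step 13 | (2S,3S)-5-bromo-N-methoxy-2-[4-(methoxymethoxy)phenyl]-N-methyl-2,3-dihydro-1-benzofuran-3-carboxamide | Brc1ccc2c(c1)[C@H](C(=O)N(C)OC)[C@@H](c1ccc(OCOC)cc1)O2
F7 | step 13 | 1-bromo-2,4-bis(methoxymethoxy)benzene | COCOc1ccc(Br)c(OCOC)c1
F8 | step 13 | [2,4-bis(methoxymethoxy)phenyl]{(2S,3S)-5-bromo-2-[4-(methoxymethoxy)phenyl]-2,3-dihydro-1-benzofuran-3-yl}methanone | Brc1ccc2c(c1)[C@H](C(=O)c1ccc(OCOC)cc1OCOC)[C@@H](c1ccc(OCOC)cc1)O2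
F9 | step 15 | 1-[2,4-bis(methoxymethoxy)phenyl]prop-2-en-1-one | C=CC(=O)c1ccc(OCOC)cc1OCOC
F10 | step 15 | (E)-3-{(2S,3S)-3-[2,4-bis(methoxymethoxy)benzoyl]-2-[4-(methoxymethoxy)phenyl]-2,3-dihydro-1-benzofuran-5-yl}-1-[2,4-bis(methoxymethoxy)phenyl]prop-2-en-1-one | O=C(/C=C/c1ccc2c(c1)[C@H](C(=O)c1ccc(OCOC)cc1OCOC)[C@@H](c1ccc(OCOC)cc1)O2)c1ccc(OCOC)cc1OCOC
F11 | step 5 | methyl 2,4-bis(methoxymethoxy)benzoate | COC(=O)c1ccc(OCOC)cc1OCOC
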